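## Structural features

The target is a 3,4-trans-diarylchroman (rings A and C) that carries ring B, a 3-hydroxy-2,4-dimethoxyphenyl group, on C3 and ring D, a resorcinol monomethyl ether, on C4. Ring D is bonded through D1 to C4, has methoxy on D2 and hydroxyl on D4, and is bonded through D6 to C3' of a second 7-hydroxychroman (rings A' and C'). C3 (R) and C4 (S) are adjacent and trans. C3' (R) is separated from C4 by the aromatic carbons D6 and D1, so no stereochemical relay is possible and the two chroman units must each be made enantiopure. The four free phenols make the final compound sensitive to oxidants and electrophiles, and C4 is a doubly benzylic methine that ionises readily once it bears a leaving group. The real difficulty is ring D: two branched secondary alkyl groups on neighbouring carbons, a C4–D1 bond between a stereogenic methine and a di-ortho-substituted arene, and two oxygens that must be told apart. The key step uses the match between the sequence D1(C)–D2(O)–D3(H)–D4(O)–D5(H)–D6(C) and the atoms of a 3,4-disubstituted cyclobutenone plus an ynol ether. The cyclobutenone supplies D1, D2, D5 and D6 (its C4, C1, C2 and C3) and the ynol ether supplies D3 and D4, so the carbonyl oxygen and the ynol oxygen arrive already differentiated.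

## Logic of the disconnections

35 to 34: the three aryl O–S bonds and the aryl O–Si bond are cut. All four phenols are thereby masked until the last operation and one hydroxide treatment frees them. The gain is that every earlier intermediate is non-phenolic and the resorcinol-type rings are electron-poor. The forward step must hydrolyse sulfonates and the silyl ether without alkylating the liberated phenoxides, so the medium contains no methanol or ethanol.

34 to 33: the D2 O–CH3 bond is cut. The ring-forming step delivers D2 as a free hydroxyl and D4 as a silyl ether, so methylation at this point fixes the differentiation. The demand is alkylation of a phenol next to a bulky group without loss of the silyl group.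

33 to 24 and 28: D2–D3 and D4–D5 are cut, together with D1–D2, the bond that is broken and re-made during the cascade. Both chromans then arrive complete and the three stereocentres are spectators. A hexasubstituted benzene is reduced to a four-membered ring and a two-carbon ynol ether. The forward step must tolerate two branched substituents on adjacent carbons and must join ketene and alkyne in one orientation only.

28 to 25: the O–Si and C–O bonds are cut, leading back through an ynolate to an acetylide. The demand is silylation on oxygen and not on carbon.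

24 to 13 and 21: the C1–C2 and C3–C4 bonds of the four-membered ring are cut. A keteniminium–alkyne [2+2] puts the amide substituent on C4 and the alkyne substituent on C3, which is the arrangement ring D needs. The two fragments are of similar size and each carries its own stereocentres. The demand is that the keteniminium ion meets no better nucleophile than the alkyne. Resorcinol dialkyl ether rings would be better nucleophiles than a terminal alkyne, so all three phenols are carried as p-toluenesulfonates and not as benzyl ethers.

13 to 12 to 11: the amide C–N bond and then the C4–CH2 bond are cut. The C4 cation is stabilised by the ring oxygen and is attacked anti to the C3 aryl group, which gives the trans relationship. An ester ketene acetal is used, followed by aminolysis, because the O-silyl ketene aminal of an acetamide tends to isomerise to the C-silyl amide. The demand is that capture of the cation is faster than proton loss from C3.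

11 to 9: the C4 carbonyl and the C2=C3 double bond are restored. A transfer hydrogenation with dynamic kinetic resolution sets C3 absolutely; the carbinol centre is sacrificed in the next step. The demand is that 10 racemises faster than it is reduced.

9 to 4 and 8, then 4 to 2 to 1 and 8 to 7 to 6 to 5: the C3–C1' bond is cut (Suzuki–Miyaura), then the pyranone ring, the C–B, C–Br and O–S bonds. The bromination must enter ortho to one methoxy and para to the other, which the two methoxy groups ensure.

21 back to 14 through 20, 19, 18, 17, 16 and 15: the terminal alkyne carbon is removed (one-carbon homologation of an aldehyde), the oxidation level is adjusted, the C3'=C4' double bond is restored (asymmetric hydrogenation sets C3'), and the O1'–C2' and C3'–C4' bonds are cut (annulation with acrolein). The demand is that the α-branched, β-aryloxy aldehyde 20 is handled without enolisation.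

## Other disconnections considered

Alternative 1: The cut is at D1–C(carbonyl) and D6–CH2. In the forward step fluoride releases the aryne from silyl aryl triflate A1, the enolate of β-keto ester A2 adds at D6, the aryl anion at D1 attacks the ketone, and fragmentation gives keto ester A3.
- In favour: the insertion runs at ambient temperature from simple materials, and the 3-methoxy group steers the enolate to the distal aryne carbon. On reliability of the key step itself this plan is the better one.
- Against: A3 has no stereocentre. Its tetra-ortho-congested diaryl ketone must still become the C4 methine with ring B trans on C3 under absolute control, and the acetate arm must be alkylated enantioselectively and closed to the second chroman.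
- Comparison: structurally, the chosen plan brings both chromans in complete and A3 brings neither. Mechanistically, an ionic insertion is less sensitive to bulk than a four-stage pericyclic cascade. In step economy the alternative needs well over ten operations after its key step, against two here.

Alternative 2: The cuts are C3–ring B and C4–C4a, made together. Aryllithium A5 adds to alkenyl boronate A4; the ate complex couples with aryl triflate A6 under Pd(OAc)2 and a chiral MandyPhos ligand (1,2-shift, then reductive elimination) to give boronate A7, which is a 1,2,2-triarylethyl boronic ester.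
- In favour: both adjacent stereocentres come from one catalyst-controlled event, and anti addition across the E-alkene fixes their relationship. On this point it equals or betters the chosen plan, which needs a reduction and a separate substitution.
- Against: β-aryl alkenyl pinacol boronates are the weak substrates of this coupling, and here the β-aryl group is 2,6-disubstituted while the migrating group and the electrophile are both ortho-substituted. A4 already contains ring D joined to the second chroman, so the central-ring problem is moved and not solved.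
- Comparison: structurally it addresses C3/C4 and not ring D. Mechanistically it depends on a metallate shift at a very crowded alkene, where the chosen plan depends on thermal steps without a catalyst. In step economy, the boron-bearing carbon must still be homologated, oxidised and closed onto the ring A oxygen (four to five steps), and A4 must be made first.

Alternative 3: The cuts are D1–D2 and D5–D6. Diene A8 adds to ynone A9, and loss of methanol and of the silyl group gives benzophenone A10.
- In favour: the polarised diene fixes the regiochemistry, and methoxy and hydroxyl emerge differentiated with no separate methylation and no siloxyalkyne. On these two points it is better than the chosen plan. The ring D–chroman bond is in place from an easily made ynone.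
- Against: A10 carries the same hindered diaryl ketone at D1 as A3, so the whole diarylchroman with two stereocentres must be built afterwards. The propargylic C3' centre of A9 can racemise through an allenolate on heating.
- Comparison: structurally it completes ring D and one chroman, the chosen plan ring D and both. Mechanistically a single cycloaddition–aromatisation is simpler than the cascade used here. In step economy it saves two late steps but adds the full construction of the first chroman.

Key step: step 19

Assumption: 2,4-dihydroxyacetophenone, 2,6-dimethoxyphenol, 2,4-dihydroxybenzaldehyde and acetylene are taken as purchasable; (triisopropylsiloxy)acetylene is not taken as a catalogue item and is made in step 18. The sense of induction in steps 7 and 13 follows the usual models and would be confirmed on the first batch.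

## Route

Step 1
Reactants: 1 2,4-dihydroxyacetophenone
Product: 2 2-hydroxy-4-(tosyloxy)acetophenone
Conditions: TsCl (1.05 equiv), K2CO3, acetone, 0 °C to rt
Reagents that add atoms: p-toluenesulfonyl chloride, Cc1ccc(cc1)S(Cl)(=O)=O
Why: Chemoselective O-sulfonylation: the C4 hydroxyl is more acidic and is not held in the hydrogen bond to the acetyl group, so one equivalent should react there; the sulfonate later keeps ring A too electron-poor to intercept the keteniminium ion of step 17.

Step 2
Reactants: 2 2-hydroxy-4-(tosyloxy)acetophenone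
Product: 4 3-iodo-7-(tosyloxy)chromen-4-one, via enaminone 3 (not isolated)
Conditions: Me2NCH(OMe)2 (1.5 equiv), toluene, 95 °C; evaporate; I2 (1.2 equiv), CHCl3, rt
Reagents that add atoms: N,N-dimethylformamide dimethyl acetal, COC(OC)N(C)C; iodine, II
Why: Condensation of the methyl ketone with the amide acetal gives the enaminone, and iodine then triggers cyclisation of the ortho-hydroxyaryl enaminone with loss of dimethylamine (iodocyclisation to a 3-iodochromone); the aryl sulfonate is inert to both reagents.

Step 3
Reactants: 5 2,6-dimethoxyphenol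
Product: 6 2,6-dimethoxyphenyl tosylate
Conditions: TsCl (1.2 equiv), Et3N, DMAP (cat.), CH2Cl2, rt
Reagents that add atoms: p-toluenesulfonyl chloride, Cc1ccc(cc1)S(Cl)(=O)=O
Why: DMAP-catalysed sulfonylation of a hindered phenol; the sulfonyloxy group removes the para-directing power of the phenol so that the methoxy groups control step 4.

Step 4
Reactants: 6 2,6-dimethoxyphenyl tosylate
Product: 7 3-bromo-2,6-dimethoxyphenyl tosylate
Conditions: NBS (1.0 equiv), MeCN, rt
Reagents that add atoms: N-bromosuccinimide, BrN1C(=O)CCC1=O
Why: Electrophilic aromatic bromination; C3 is ortho to one methoxy group and para to the other, whereas C4 is meta to both, so the bromine should enter at C3 and give the ring B substitution pattern.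

Step 5
Reactants: 7 3-bromo-2,6-dimethoxyphenyl tosylate
Product: 8 2,6-dimethoxy-3-(4,4,5,5-tetramethyl-1,3,2-dioxaborolan-2-yl)phenyl tosylate
Conditions: B2pin2 (1.2 equiv), Pd(dppf)Cl2 (3 mol%), KOAc (3 equiv), 1,4-dioxane, 90 °C
Reagents that add atoms: bis(pinacolato)diboron, CC1(C)OB(OC1(C)C)B1OC(C)(C)C(C)(C)O1
Why: Miyaura borylation of the aryl bromide; the aryl sulfonate does not undergo oxidative addition with this catalyst.

Step 6
Reactants: 4 3-iodo-7-(tosyloxy)chromen-4-one; 8 2,6-dimethoxy-3-(4,4,5,5-tetramethyl-1,3,2-dioxaborolan-2-yl)phenyl tosylate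
Product: 9 3-[2,4-dimethoxy-3-(tosyloxy)phenyl]-7-(tosyloxy)chromen-4-one (isoflavone)
Conditions: Pd(dppf)Cl2 (5 mol%), Na2CO3 (2 M aq.), DME, 80 °C
Reagents that add atoms: none
Why: Suzuki–Miyaura coupling of a 3-iodochromone forms the C3–C1' bond; the carbon–iodine bond reacts far faster than either aryl sulfonate.

Step 7
Reactants: 9 3-[2,4-dimethoxy-3-(tosyloxy)phenyl]-7-(tosyloxy)chromen-4-one
Product: 11 (3R,4R)-3-[2,4-dimethoxy-3-(tosyloxy)phenyl]-7-(tosyloxy)chroman-4-ol (3,4-cis), via isoflavanone 10 (not isolated)
Conditions: RuCl[(R,R)-TsDPEN](p-cymene) (3 mol%), HCO2H/Et3N (5:2), EtOAc, 45 °C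
Reagents that add atoms: none
Why: Noyori–Ikariya transfer hydrogenation run as a domino: conjugate reduction gives isoflavanone 10, which racemises through its enol under Et3N while the (R,R) catalyst reduces one enantiomer faster (dynamic kinetic resolution), delivering hydride to the carbonyl face that gives 4R and cis to the aryl group; this fixes C3 as R, the configuration kept to the target.

Step 8
Reactants: 11 (3R,4R)-3-[2,4-dimethoxy-3-(tosyloxy)phenyl]-7-(tosyloxy)chroman-4-ol
Product: 12 methyl 2-{(3R,4S)-3-[2,4-dimethoxy-3-(tosyloxy)phenyl]-7-(tosyloxy)chroman-4-yl}acetate (3,4-trans)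
Conditions: CH2=C(OMe)OTBS (3 equiv), TMSOTf (0.2 equiv), CH2Cl2, −78 to −30 °C
Reagents that add atoms: 1-(tert-butyldimethylsilyloxy)-1-methoxyethene, C=C(OC)O[Si](C)(C)C(C)(C)C
Why: Mukaiyama-type SN1 substitution: ionisation gives the C4 cation stabilised by the ortho ring oxygen, and the silyl ketene acetal should add to the face anti to the C3 aryl group (and anti to any bridging by the 2'-methoxy oxygen), which sets C4 trans to C3; C3 is untouched as long as capture outruns proton loss to the chromene.

Step 9
Reactants: 12 methyl 2-{(3R,4S)-3-[2,4-dimethoxy-3-(tosyloxy)phenyl]-7-(tosyloxy)chroman-4-yl}acetate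
Product: 13 2-{(3R,4S)-3-[2,4-dimethoxy-3-(tosyloxy)phenyl]-7-(tosyloxy)chroman-4-yl}-N,N-dimethylacetamide
Conditions: Me2NH·HCl (3 equiv), AlMe3 (3 equiv), toluene, 0 to 50 °C; aq. HCl work-up
Reagents that add atoms: dimethylamine hydrochloride, CNC.Cl
Why: Weinreb-type aminolysis of the methyl ester by the dimethylaluminium amide gives the tertiary amide that keteniminium formation requires; C4 is not alpha to the carbonyl and the aryl sulfonates are not attacked by the aluminium amide.

Step 10
Reactants: 14 2,4-dihydroxybenzaldehyde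
Product: 15 2-hydroxy-4-(tosyloxy)benzaldehyde
Conditions: TsCl (1.05 equiv), K2CO3, acetone, 0 °C to rt
Reagents that add atoms: p-toluenesulfonyl chloride, Cc1ccc(cc1)S(Cl)(=O)=O
Why: Same chemoselective sulfonylation as in step 1; the hydroxyl ortho to the formyl group is hydrogen-bonded and stays free for the annulation.

Step 11
Reactants: 15 2-hydroxy-4-(tosyloxy)benzaldehyde
Product: 16 7-(tosyloxy)-2H-chromene-3-carbaldehyde
Conditions: acrolein (1.5 equiv), K2CO3 (1 equiv), 1,4-dioxane, 80 °C
Reagents that add atoms: acrolein, C=CC=O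
Why: Oxa-Michael addition of the phenoxide to acrolein followed by intramolecular aldol condensation closes the pyran ring (chromene annulation of a salicylaldehyde).

Step 12
Reactants: 16 7-(tosyloxy)-2H-chromene-3-carbaldehyde
Product: 17 7-(tosyloxy)-2H-chromene-3-carboxylic acid
Conditions: NaClO2, NaH2PO4, 2-methyl-2-butene, t-BuOH/H2O, rt
Reagents that add atoms: sodium chlorite, [Na+].[O-]Cl=O
Why: Pinnick oxidation of the enal; the conditions are near neutral and leave the sulfonate and the ring double bond alone.

Step 13
Reactants: 17 7-(tosyloxy)-2H-chromene-3-carboxylic acid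
Product: 18 (S)-7-(tosyloxy)chroman-3-carboxylic acid
Conditions: [Ir(cod)(SIPHOX)]BArF (1 mol%; spiro phosphine–oxazoline ligand, antipode chosen for the S acid), H2 (6 bar), Et3N (0.5 equiv), MeOH, rt
Reagents that add atoms: none
Why: Carboxylate-directed asymmetric hydrogenation of a cyclic α,β-unsaturated acid sets C3'; the ligand antipode that gives the S acid is selected in a pilot run, and S here corresponds to R at C3' of the target because the substituent priorities change.

Step 14
Reactants: 18 (S)-7-(tosyloxy)chroman-3-carboxylic acid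
Product: 19 (R)-[7-(tosyloxy)chroman-3-yl]methanol
Conditions: BH3·SMe2 (1.5 equiv), THF, 0 °C to rt; aqueous work-up
Reagents that add atoms: none
Why: Borane reduces the carboxylic acid chemoselectively through the acyloxyborane; the aryl sulfonate is inert and the stereocentre is not enolised.

Step 15
Reactants: 19 (R)-[7-(tosyloxy)chroman-3-yl]methanol
Product: 20 (S)-7-(tosyloxy)chroman-3-carbaldehyde
Conditions: Dess–Martin periodinane (1.2 equiv), NaHCO3, CH2Cl2, 0 °C; used crude at once
Reagents that add atoms: none
Why: Dess–Martin oxidation under buffered, non-basic conditions keeps the α-branched, β-aryloxy aldehyde from enolising; it is not stored.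

Step 16
Reactants: 20 (S)-7-(tosyloxy)chroman-3-carbaldehyde
Product: 21 (R)-3-ethynyl-7-(tosyloxy)chroman
Conditions: MeC(O)C(N2)P(O)(OMe)2 (1.3 equiv), K2CO3 (2 equiv), MeOH, 0 °C to rt
Reagents that add atoms: dimethyl (1-diazo-2-oxopropyl)phosphonate, COP(=O)(OC)C(=[N+]=[N-])C(C)=O
Why: Ohira–Bestmann (Seyferth–Gilbert) homologation: the deacylated diazophosphonate anion adds to the aldehyde, cycloelimination gives the diazoalkene and a 1,2-hydrogen shift gives the alkyne; addition to the carbonyl should be faster than enolisation at 0 °C, so C3' is retained.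

Step 17
Reactants: 13 2-{(3R,4S)-3-[2,4-dimethoxy-3-(tosyloxy)phenyl]-7-(tosyloxy)chroman-4-yl}-N,N-dimethylacetamide; 21 (R)-3-ethynyl-7-(tosyloxy)chroman
Product: 24 4-{(3R)-3-[2,4-dimethoxy-3-(tosyloxy)phenyl]-7-(tosyloxy)chroman-4-yl}-3-[(3R)-7-(tosyloxy)chroman-3-yl]cyclobut-2-en-1-one (3,4-trans chroman as in 13; both epimers at the ring sp3 carbon), via keteniminium triflate 22 (not isolated), via cyclobuteniminium triflate 23 (not isolated)
Conditions: 13 (1.3 equiv), Tf2O (1.3 equiv), 2,4,6-collidine (1.4 equiv), ClCH2CH2Cl, −20 to 60 °C; then aq. NaHCO3, rt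
Reagents that add atoms: water, O
Why: Ghosez-type keteniminium–alkyne [2+2]: O-triflation and elimination give 22, the terminal alkyne carbon attacks its central carbon and the developing vinyl cation closes on the α-carbon, which puts the chromanyl group on C3 and the isoflavanyl group on C4; hydrolysis of 23 gives the enone. The sulfonates make rings A and A' poor nucleophiles and lower the reactivity of ring B, so the alkyne should be the best partner for 22; the epimers at C4 of the four-membered ring converge in step 19.

Step 18
Reactants: 25 acetylene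
Product: 28 (triisopropylsiloxy)acetylene, via lithium acetylide 26 (not isolated), via lithium ethynolate 27 (not isolated)
Conditions: HC≡CH (excess), n-BuLi (1.0 equiv), THF, −78 °C; t-BuOOLi (from t-BuOOH and LiHMDS), −78 to −20 °C; TIPSOTf (1.0 equiv), −78 to 0 °C
Reagents that add atoms: tert-butyl hydroperoxide, CC(C)(C)OO; triisopropylsilyl trifluoromethanesulfonate, CC(C)[Si](OS(=O)(=O)C(F)(F)F)(C(C)C)C(C)C
Why: Electrophilic oxygenation of the lithium acetylide by lithium tert-butyl peroxide gives the ynolate, and the hard, bulky silyl triflate should silylate on oxygen, as it does with ynolates from 1-alkynes; the triisopropylsilyl group is chosen because it slows the 1,3-shift to the silylketene.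

Step 19
Reactants: 24 4-{(3R)-3-[2,4-dimethoxy-3-(tosyloxy)phenyl]-7-(tosyloxy)chroman-4-yl}-3-[(3R)-7-(tosyloxy)chroman-3-yl]cyclobut-2-en-1-one; 28 (triisopropylsiloxy)acetylene
Product: 33 2-{(3R,4S)-3-[2,4-dimethoxy-3-(tosyloxy)phenyl]-7-(tosyloxy)chroman-4-yl}-3-[(3R)-7-(tosyloxy)chroman-3-yl]-5-(triisopropylsiloxy)phenol (ring D with D2 hydroxyl and D4 silyl ether), via vinylketene 29 (not isolated), via alkenylcyclobutenone 30 (not isolated), via dienylketene 31 (not isolated), via cyclohexadienone 32 (not isolated)
Conditions: 28 (2.0 equiv), toluene (0.1 M), 80 °C then 110 °C, Ar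
Reagents that add atoms: none
Why: Thermal 4π electrocyclic opening of 24 (both ring epimers) gives vinylketene 29, with the bulky isoflavanyl group rotating outward. The ynol ether 28 adds to the ketene C=C in a [2+2] cycloaddition, its nucleophilic CH carbon bonding to the ketene carbonyl carbon, to give 30 (bonds D2–D3 and D4–D5). A second 4π opening gives dienylketene 31, which closes ring D by thermal disrotatory 6π electrocyclisation between the ketene carbon (D2) and the isoflavanyl-bearing alkene terminus (D1); tautomerisation of dienone 32 gives the phenol. The closest known reaction type is the Danheiser benzannulation of cyclobutenones with siloxyalkynes to resorcinol monosilyl ethers. No stereocentre is formed; C3, C4 and C3' are spectators, and the C4 hydrogen is not placed for a 1,5-shift in the E-vinylketene. The step needs one orientation of the ketene–alkyne union, which the polarity of 28 secures, so that the siloxy carbon becomes D4, meta to the new D2 hydroxyl, and the two oxygens emerge differentiated. It also needs the ketene to add to 28 and not to itself or to the product phenol, which the excess of 28 and moderate dilution favour; the sulfonates and the silyl ether are thermally inert.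

Step 20
Reactants: 33 2-{(3R,4S)-3-[2,4-dimethoxy-3-(tosyloxy)phenyl]-7-(tosyloxy)chroman-4-yl}-3-[(3R)-7-(tosyloxy)chroman-3-yl]-5-(triisopropylsiloxy)phenol
Product: 34 the D2 methyl ether of 33: (3R,4S)-4-{2-methoxy-6-[(3R)-7-(tosyloxy)chroman-3-yl]-4-(triisopropylsiloxy)phenyl}-3-[2,4-dimethoxy-3-(tosyloxy)phenyl]chroman-7-yl tosylate
Conditions: MeI (5 equiv), K2CO3 (3 equiv), acetone, 45 °C
Reagents that add atoms: iodomethane, CI
Why: Williamson methylation of the only free phenol; carbonate in acetone is too weak to cleave the aryl triisopropylsilyl ether or the sulfonates, and the meta relationship of D2 and D4 rules out silyl migration.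

Step 21
Reactants: 34 the D2 methyl ether of 33
Product: 35 3-[(3R)-7-hydroxychroman-3-yl]-4-[(3R,4S)-7-hydroxy-3-(3-hydroxy-2,4-dimethoxyphenyl)chroman-4-yl]-5-methoxyphenol (CNP0305801.1)
Conditions: KOH (20 equiv), t-BuOH/1,4-dioxane/H2O, 80 °C, Ar; then 1 M HCl to pH 5
Reagents that add atoms: none
Why: Hydroxide attacks sulfur of the three aryl sulfonates (S–O cleavage, aryl oxygen retained) and silicon of the aryl silyl ether, each releasing a phenoxide; no methanol or ethanol is present, so no alkyl tosylate can form and re-alkylate the phenoxides, and none of the three stereocentres bears an acidic hydrogen.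

## Compound list

1 | 2,4-dihydroxyacetophenone | CC(=O)c1ccc(O)cc1O | starting material
2 | 2-hydroxy-4-(tosyloxy)acetophenone | CC(=O)c1ccc(OS(=O)(=O)c2ccc(C)cc2)cc1O | intermediate
3 | (E)-3-(dimethylamino)-1-[2-hydroxy-4-(tosyloxy)phenyl]prop-2-en-1-one | CN(C)/C=C/C(=O)c1ccc(OS(=O)(=O)c2ccc(C)cc2)cc1O | intermediate
4 | 3-iodo-7-(tosyloxy)chromen-4-one | O=c1c(I)coc2cc(OS(=O)(=O)c3ccc(C)cc3)ccc12 | intermediate
5 | 2,6-dimethoxyphenol | COc1cccc(OC)c1O | starting material
6 | 2,6-dimethoxyphenyl tosylate | COc1cccc(OC)c1OS(=O)(=O)c1ccc(C)cc1 | intermediate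
7 | 3-bromo-2,6-dimethoxyphenyl tosylate | COc1ccc(Br)c(OC)c1OS(=O)(=O)c1ccc(C)cc1 | intermediate
8 | 2,6-dimethoxy-3-(pinacolatoboryl)phenyl tosylate | COc1ccc(B2OC(C)(C)C(C)(C)O2)c(OC)c1OS(=O)(=O)c1ccc(C)cc1 | intermediate
9 | 3-[2,4-dimethoxy-3-(tosyloxy)phenyl]-7-(tosyloxy)chromen-4-one | COc1ccc(-c2coc3cc(OS(=O)(=O)c4ccc(C)cc4)ccc3c2=O)c(OC)c1OS(=O)(=O)c1ccc(C)cc1 | intermediate
10 | 3-[2,4-dimethoxy-3-(tosyloxy)phenyl]-7-(tosyloxy)chroman-4-one (racemising at C3) | COc1ccc(C2COc3cc(OS(=O)(=O)c4ccc(C)cc4)ccc3C2=O)c(OC)c1OS(=O)(=O)c1ccc(C)cc1 | intermediate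
11 | (3R,4R)-3-[2,4-dimethoxy-3-(tosyloxy)phenyl]-7-(tosyloxy)chroman-4-ol | COc1ccc([C@@H]2COc3cc(OS(=O)(=O)c4ccc(C)cc4)ccc3[C@@H]2O)c(OC)c1OS(=O)(=O)c1ccc(C)cc1 | intermediate
12 | methyl 2-{(3R,4S)-3-[2,4-dimethoxy-3-(tosyloxy)phenyl]-7-(tosyloxy)chroman-4-yl}acetate | COc1ccc([C@@H]2COc3cc(OS(=O)(=O)c4ccc(C)cc4)ccc3[C@H]2CC(=O)OC)c(OC)c1OS(=O)(=O)c1ccc(C)cc1 | intermediate
13 | 2-{(3R,4S)-3-[2,4-dimethoxy-3-(tosyloxy)phenyl]-7-(tosyloxy)chroman-4-yl}-N,N-dimethylacetamide | COc1ccc([C@@H]2COc3cc(OS(=O)(=O)c4ccc(C)cc4)ccc3[C@H]2CC(=O)N(C)C)c(OC)c1OS(=O)(=O)c1ccc(C)cc1 | intermediate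
14 | 2,4-dihydroxybenzaldehyde | O=Cc1ccc(O)cc1O | starting material
15 | 2-hydroxy-4-(tosyloxy)benzaldehyde | O=Cc1ccc(OS(=O)(=O)c2ccc(C)cc2)cc1O | intermediate
16 | 7-(tosyloxy)-2H-chromene-3-carbaldehyde | O=CC1=Cc2ccc(OS(=O)(=O)c3ccc(C)cc3)cc2OC1 | intermediate
17 | 7-(tosyloxy)-2H-chromene-3-carboxylic acid | OC(=O)C1=Cc2ccc(OS(=O)(=O)c3ccc(C)cc3)cc2OC1 | intermediate
18 | (S)-7-(tosyloxy)chroman-3-carboxylic acid | OC(=O)[C@@H]1COc2cc(OS(=O)(=O)c3ccc(C)cc3)ccc2C1 | intermediate
19 | (R)-[7-(tosyloxy)chroman-3-yl]methanol | OC[C@@H]1COc2cc(OS(=O)(=O)c3ccc(C)cc3)ccc2C1 | intermediate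
20 | (S)-7-(tosyloxy)chroman-3-carbaldehyde | O=C[C@@H]1COc2cc(OS(=O)(=O)c3ccc(C)cc3)ccc2C1 | intermediate
21 | (R)-3-ethynyl-7-(tosyloxy)chroman | C#C[C@@H]1COc2cc(OS(=O)(=O)c3ccc(C)cc3)ccc2C1 | intermediate
22 | keteniminium triflate from 13 | COc1ccc([C@@H]2COc3cc(OS(=O)(=O)c4ccc(C)cc4)ccc3[C@H]2C=C=[N+](C)C)c(OC)c1OS(=O)(=O)c1ccc(C)cc1.[O-]S(=O)(=O)C(F)(F)F | intermediate
23 | cyclobuteniminium triflate (N,N-dimethyliminium of 24) | COc1ccc([C@@H]2COc3cc(OS(=O)(=O)c4ccc(C)cc4)ccc3[C@H]2C2C(=[N+](C)C)C=C2[C@@H]2COc3cc(OS(=O)(=O)c4ccc(C)cc4)ccc3C2)c(OC)c1OS(=O)(=O)c1ccc(C)cc1.[O-]S(=O)(=O)C(F)(F)F | intermediate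
24 | 4-(trans-isoflavan-4-yl)-3-(chroman-3-yl)cyclobut-2-enone, tris(tosylate), epimers at the ring sp3 carbon | COc1ccc([C@@H]2COc3cc(OS(=O)(=O)c4ccc(C)cc4)ccc3[C@H]2C2C(=O)C=C2[C@@H]2COc3cc(OS(=O)(=O)c4ccc(C)cc4)ccc3C2)c(OC)c1OS(=O)(=O)c1ccc(C)cc1 | intermediate
25 | acetylene | C#C | starting material
26 | lithium acetylide | [Li]C#C | intermediate
27 | lithium ethynolate | [Li]OC#C | intermediate
28 | (triisopropylsiloxy)acetylene | C#CO[Si](C(C)C)(C(C)C)C(C)C | intermediate
29 | E-vinylketene from ring opening of 24 | COc1ccc([C@@H]2COc3cc(OS(=O)(=O)c4ccc(C)cc4)ccc3[C@H]2/C=C(/C=C=O)[C@@H]2COc3cc(OS(=O)(=O)c4ccc(C)cc4)ccc3C2)c(OC)c1OS(=O)(=O)c1ccc(C)cc1 | intermediate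
30 | 4-alkenyl-3-(triisopropylsiloxy)cyclobut-2-enone from 29 and 28 (epimers at the ring sp3 carbon) | COc1ccc([C@@H]2COc3cc(OS(=O)(=O)c4ccc(C)cc4)ccc3[C@H]2/C=C(/C2C(=O)C=C2O[Si](C(C)C)(C(C)C)C(C)C)[C@@H]2COc3cc(OS(=O)(=O)c4ccc(C)cc4)ccc3C2)c(OC)c1OS(=O)(=O)c1ccc(C)cc1 | intermediate
31 | 3-siloxy dienylketene from ring opening of 30 | COc1ccc([C@@H]2COc3cc(OS(=O)(=O)c4ccc(C)cc4)ccc3[C@H]2/C=C(/C=C(\C=C=O)O[Si](C(C)C)(C(C)C)C(C)C)[C@@H]2COc3cc(OS(=O)(=O)c4ccc(C)cc4)ccc3C2)c(OC)c1OS(=O)(=O)c1ccc(C)cc1 | intermediate
32 | cyclohexa-2,4-dienone, keto tautomer of 33 | COc1ccc([C@@H]2COc3cc(OS(=O)(=O)c4ccc(C)cc4)ccc3[C@H]2C2C(=O)C=C(O[Si](C(C)C)(C(C)C)C(C)C)C=C2[C@@H]2COc3cc(OS(=O)(=O)c4ccc(C)cc4)ccc3C2)c(OC)c1OS(=O)(=O)c1ccc(C)cc1 | intermediate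
33 | ring-D phenol with D2 hydroxyl and D4 triisopropylsilyl ether, tris(tosylate) | COc1ccc([C@@H]2COc3cc(OS(=O)(=O)c4ccc(C)cc4)ccc3[C@H]2c2c(O)cc(O[Si](C(C)C)(C(C)C)C(C)C)cc2[C@@H]2COc3cc(OS(=O)(=O)c4ccc(C)cc4)ccc3C2)c(OC)c1OS(=O)(=O)c1ccc(C)cc1 | intermediate
34 | D2 methyl ether of 33 | COc1ccc([C@@H]2COc3cc(OS(=O)(=O)c4ccc(C)cc4)ccc3[C@H]2c2c(OC)cc(O[Si](C(C)C)(C(C)C)C(C)C)cc2[C@@H]2COc3cc(OS(=O)(=O)c4ccc(C)cc4)ccc3C2)c(OC)c1OS(=O)(=O)c1ccc(C)cc1 | intermediate
35 | 3-[(3R)-7-hydroxychroman-3-yl]-4-[(3R,4S)-7-hydroxy-3-(3-hydroxy-2,4-dimethoxyphenyl)chroman-4-yl]-5-methoxyphenol | COc1ccc([C@@H]2COc3cc(O)ccc3[C@H]2c2c(OC)cc(O)cc2[C@@H]2COc3cc(O)ccc3C2)c(OC)c1O | target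

## Step count and least certain steps

Total step count: 21. Longest linear sequence: 11 steps (steps 10–16, then 17, 19, 20, 21; the ring B branch through steps 3–9 is equally long).

Step 19 (key step). The likely failure is slow [2+2] capture of the congested vinylketene, which would let ketene dimerisation, acylation of the product phenol by the ketene, or the thermal silyl shift of the siloxyalkyne to a silylketene take over; the 6π closure between two carbons that both carry branched groups may also be slow. The fallback sets out from ester 12 and acid 18 and comes back at 33; it builds ring D by a polyketide-type aldol aromatisation instead of a pericyclic cascade. Acid 18 is activated with 1,1'-carbonyldiimidazole to N-acylimidazole F1, which acylates the lithium enolate of acetone (LiHMDS, THF, −78 °C) to give β-diketone F2. Its dianion (LDA, 2.2 equiv, −78 °C, deprotonation at the methyl terminus) is acylated by 12 to give 1,3,5-triketone F3. Dilute aqueous K2CO3 in THF at room temperature should bring about the intramolecular aldol condensation between the methylene next to the isoflavanyl group and the chromanyl ketone, and enolisation gives resorcinol F4. The D4 hydroxyl, which has no ortho substituent, is then silylated selectively (TIPSCl, imidazole, DMF) to give 33. The enolisable C3' centre is exposed to base in this sequence and would have to be watched.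

Step 17. The likely failure is capture of the keteniminium ion by an arene (C5' of the dimethoxy ring B is still activated) or its decay before the slowly reacting terminal alkyne adds. The fallback sets out from 21 and 13 and comes back at 24; it replaces the alkyne by the faster-reacting alkene and introduces the ring double bond afterwards. Semi-hydrogenation of 21 (lead-poisoned Pd/CaCO3, quinoline, H2) gives (R)-3-vinyl-7-(tosyloxy)chroman F5. The same Tf2O/collidine activation of 13 in the presence of F5, then hydrolysis, gives cyclobutanone F6, with the isoflavanyl group on the α-carbon and the chromanyl group on the β-carbon. Kinetic enolisation on the methylene side (LiHMDS, Me3SiCl, −78 °C) gives trimethylsilyl enol ether F7, PhSeCl gives α-phenylselanyl ketone F8, and oxidation with H2O2 followed by syn elimination of the selenoxide, which can only go toward the chromanyl-bearing carbon, returns 24.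

Step 8. The likely failure is loss of the C3 proton from the C4 cation to give the 2H-chromene, with erosion of the C3 configuration if protonation is reversible, or incomplete trans selectivity. The fallback sets out from 11 and comes back at 12; it replaces the cation by a stereospecific displacement with inversion. Alcohol 11 (3,4-cis) is alkylated with dimethyl malonate under Mitsunobu-type conditions with (cyanomethylene)tributylphosphorane (toluene, 100 °C) to give trans malonate F9, and Krapcho demethoxycarbonylation (LiCl, wet DMSO, 130 °C) gives 12.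

Step 18. The likely failure is silylation of the parent ynolate on carbon, which gives the silylketene, or disproportionation of the monolithium acetylide before oxygenation. The fallback does not branch from a numbered compound: it replaces 25 by commercial chloroacetaldehyde F10 and comes back at 28; it forms the O–Si bond first and the triple bond last. F10 is converted with TIPSOTf and Et3N into (Z)-2-chlorovinyl triisopropylsilyl ether F11 (the E isomer serves equally), and double deprotonation with LDA (2.2 equiv, THF, −78 °C) followed by an aqueous quench eliminates chloride to give 28, in the manner of the classical alkoxyacetylene synthesis.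

Step 16. The likely failure is base-mediated enolisation of aldehyde 20 under K2CO3/MeOH, which leads to epimerisation at C3' or to ring opening by retro-oxa-Michael elimination. The fallback sets out from 20 and comes back at 21; it uses a Corey–Fuchs sequence so that the aldehyde meets only a neutral ylide. CBr4 and PPh3 (CH2Cl2, 0 °C) give 1,1-dibromoalkene F12, and n-BuLi (2.1 equiv, THF, −78 °C, then NH4Cl) gives 21 by bromine–lithium exchange and 1,2-shift; at this temperature the exchange should be faster than attack on the aryl sulfonate.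

## Further compounds

F1 | step 19 | 1-[(3S)-7-(tosyloxy)chroman-3-carbonyl]imidazole | O=C([C@@H]1COc2cc(OS(=O)(=O)c3ccc(C)cc3)ccc2C1)n1ccnc1
F2 | step 19 | 1-[(3S)-7-(tosyloxy)chroman-3-yl]butane-1,3-dione | CC(=O)CC(=O)[C@@H]1COc2cc(OS(=O)(=O)c3ccc(C)cc3)ccc2C1
F3 | step 19 | 1-[(3S)-7-(tosyloxy)chroman-3-yl]-6-{(3R,4S)-3-[2,4-dimethoxy-3-(tosyloxy)phenyl]-7-(tosyloxy)chroman-4-yl}hexane-1,3,5-trione | COc1ccc([C@@H]2COc3cc(OS(=O)(=O)c4ccc(C)cc4)ccc3[C@H]2CC(=O)CC(=O)CC(=O)[C@@H]2COc3cc(OS(=O)(=O)c4ccc(C)cc4)ccc3C2)c(OC)c1OS(=O)(=O)c1ccc(C)cc1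
F4 | step 19 | ring-D resorcinol with free D2 and D4 hydroxyls, tris(tosylate) | COc1ccc([C@@H]2COc3cc(OS(=O)(=O)c4ccc(C)cc4)ccc3[C@H]2c2c(O)cc(O)cc2[C@@H]2COc3cc(OS(=O)(=O)c4ccc(C)cc4)ccc3C2)c(OC)c1OS(=O)(=O)c1ccc(C)cc1
F5 | step 17 | (R)-3-vinyl-7-(tosyloxy)chroman | C=C[C@@H]1COc2cc(OS(=O)(=O)c3ccc(C)cc3)ccc2C1
F6 | step 17 | 2-(trans-isoflavan-4-yl)-3-(chroman-3-yl)cyclobutanone, tris(tosylate) | COc1ccc([C@@H]2COc3cc(OS(=O)(=O)c4ccc(C)cc4)ccc3[C@H]2C2C(=O)CC2[C@@H]2COc3cc(OS(=O)(=O)c4ccc(C)cc4)ccc3C2)c(OC)c1OS(=O)(=O)c1ccc(C)cc1
F7 | step 17 | trimethylsilyl enol ether of F6 on the methylene side | COc1ccc([C@@H]2COc3cc(OS(=O)(=O)c4ccc(C)cc4)ccc3[C@H]2C2C(O[Si](C)(C)C)=CC2[C@@H]2COc3cc(OS(=O)(=O)c4ccc(C)cc4)ccc3C2)c(OC)c1OS(=O)(=O)c1ccc(C)cc1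
F8 | step 17 | 4-(phenylselanyl) derivative of cyclobutanone F6 | COc1ccc([C@@H]2COc3cc(OS(=O)(=O)c4ccc(C)cc4)ccc3[C@H]2C2C(=O)C([Se]c3ccccc3)C2[C@@H]2COc3cc(OS(=O)(=O)c4ccc(C)cc4)ccc3C2)c(OC)c1OS(=O)(=O)c1ccc(C)cc1
F9 | step 8 | dimethyl 2-{trans-3-[2,4-dimethoxy-3-(tosyloxy)phenyl]-7-(tosyloxy)chroman-4-yl}malonate | COc1ccc([C@@H]2COc3cc(OS(=O)(=O)c4ccc(C)cc4)ccc3[C@H]2C(C(=O)OC)C(=O)OC)c(OC)c1OS(=O)(=O)c1ccc(C)cc1
F10 | step 18 | chloroacetaldehyde | O=CCCl
F11 | step 18 | (Z)-2-chlorovinyl triisopropylsilyl ether | Cl/C=C\O[Si](C(C)C)(C(C)C)C(C)C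
F12 | step 16 | (R)-3-(2,2-dibromovinyl)-7-(tosyloxy)chroman | BrC(Br)=C[C@@H]1COc2cc(OS(=O)(=O)c3ccc(C)cc3)ccc2C1
A1 | alternative 1 | 5-(benzyloxy)-3-methoxy-2-(trimethylsilyl)phenyl trifluoromethanesulfonate | COc1cc(OCc2ccccc2)cc(OS(=O)(=O)C(F)(F)F)c1[Si](C)(C)C
A2 | alternative 1 | methyl 3-[4-(benzyloxy)-2-(methoxymethoxy)phenyl]-3-oxopropanoate | COCOc1cc(OCc2ccccc2)ccc1C(=O)CC(=O)OC
A3 | alternative 1 | methyl {2-[4-(benzyloxy)-2-(methoxymethoxy)benzoyl]-5-(benzyloxy)-3-methoxyphenyl}acetate | COCOc1cc(OCc2ccccc2)ccc1C(=O)c1c(OC)cc(OCc2ccccc2)cc1CC(=O)OC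
A4 | alternative 2 | (E)-2-{4-(benzyloxy)-2-methoxy-6-[(3R)-7-(benzyloxy)chroman-3-yl]styryl}-4,4,5,5-tetramethyl-1,3,2-dioxaborolane | COc1cc(OCc2ccccc2)cc([C@@H]2COc3cc(OCc4ccccc4)ccc3C2)c1/C=C/B1OC(C)(C)C(C)(C)O1
A5 | alternative 2 | [3-(benzyloxy)-2,4-dimethoxyphenyl]lithium | [Li]c1ccc(OC)c(OCc2ccccc2)c1OC
A6 | alternative 2 | 4-(benzyloxy)-2-(methoxymethoxy)phenyl trifluoromethanesulfonate | COCOc1cc(OCc2ccccc2)ccc1OS(=O)(=O)C(F)(F)F
A7 | alternative 2 | 1,2,2-triarylethyl pinacol boronate with C3 and C4 set | COc1ccc([C@H](B2OC(C)(C)C(C)(C)O2)[C@@H](c2ccc(OCc3ccccc3)cc2OCOC)c2c(OC)cc(OCc3ccccc3)cc2[C@@H]2COc3cc(OCc4ccccc4)ccc3C2)c(OC)c1OCc1ccccc1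
A8 | alternative 3 | 1,1-dimethoxy-3-(trimethylsilyloxy)buta-1,3-diene | COC(OC)=CC(=C)O[Si](C)(C)C
A9 | alternative 3 | 1-[4-(benzyloxy)-2-(methoxymethoxy)phenyl]-3-[(3R)-7-(benzyloxy)chroman-3-yl]prop-2-yn-1-one | COCOc1cc(OCc2ccccc2)ccc1C(=O)C#C[C@@H]1COc2cc(OCc3ccccc3)ccc2C1
A10 | alternative 3 | [4-(benzyloxy)-2-(methoxymethoxy)phenyl]{2-[(3R)-7-(benzyloxy)chroman-3-yl]-4-hydroxy-6-methoxyphenyl}methanone | COCOc1cc(OCc2ccccc2)ccc1C(=O)c1c(OC)cc(O)cc1[C@@H]1COc2cc(OCc3ccccc3)ccc2C1
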